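**Strategy.** Ring B is a 3-alkyl-2,4-dihydroxyaryl ketone: C1 carries the pyrrolyl carbonyl, C2 and C4 the hydroxyls, C3 the three-carbon chain, and C5/C6 are unsubstituted. The route cuts the C1–C2 and C5–C6 bonds. One Diels–Alder reaction joins a 2-alkyl-1-methoxy-1,3-bis(trimethylsilyloxy)butadiene, which already holds the chain with its pyrrolyl ketone masked as a dioxolane, to an N-Boc dichloropyrrolyl ethynyl ketone. This closes ring B, and loss of methanol plus desilylation gives the fully substituted resorcinol without any substitution on the arene. Both partners come from one Weinreb amide, and one acid treatment then releases the target.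

Key step: step 10

Remark: the target is achiral. The sp3 centres that appear on the way (in 5, 11, 16 and 18) are racemic and are erased later. The enol-ether double bonds of 12 and 13 may form as E/Z mixtures that converge on the same arene, so no geometry is drawn. Metal salts (conjugate bases) of numbered compounds are referred to by the number of the parent.

Step 1
Reactants: 1 4,5-dichloro-1H-pyrrole-2-carboxylic acid
Product: 3 4,5-dichloro-N-methoxy-N-methyl-1H-pyrrole-2-carboxamide, via acyl imidazolide 2 (not isolated)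
Conditions: CDI (1.1 equiv), THF, rt; then MeNH(OMe)·HCl (1.5 equiv), rt
Reagents that add atoms: N,O-dimethylhydroxylamine hydrochloride, CNOC.Cl
Why: Amide coupling through the acyl imidazolide, which acylates the hydroxylamine under near-neutral conditions that leave the electron-poor pyrrole N–H alone.

Step 2
Reactants: 3 4,5-dichloro-N-methoxy-N-methyl-1H-pyrrole-2-carboxamide; 4 vinylmagnesium bromide
Product: 6 1-(4,5-dichloro-1H-pyrrol-2-yl)prop-2-en-1-one, via magnesium hemiaminal 5 (not isolated)
Conditions: CH2=CHMgBr (3 equiv), THF, −20 → 0 °C; inverse quench into cold 1 M HCl; crude used at once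
Reagents that add atoms: vinylmagnesium bromide (4), C=C[Mg]Br
Why: Weinreb ketone synthesis, in which one equivalent of Grignard reagent removes the N–H proton, a second adds to give a chelated adduct that cannot over-add, and the inverse acidic quench protonates the released hydroxylamine before it can add to the enone.

Step 3
Reactants: 6 1-(4,5-dichloro-1H-pyrrol-2-yl)prop-2-en-1-one
Product: 8 2-(2-bromoethyl)-2-(4,5-dichloro-1H-pyrrol-2-yl)-1,3-dioxolane, via bromoketone 7 (not isolated)
Conditions: Me3SiBr (3 equiv), HOCH2CH2OH (4 equiv), CH2Cl2, 0 °C → rt; cold NaHCO3 (aq)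
Reagents that add atoms: bromotrimethylsilane, C[Si](C)(C)Br; ethylene glycol, OCCO
Why: Conjugate hydrobromination of the enone followed by acid-catalysed ketalisation, a known one-pot route from enones to β-bromo ketals in which the silyl bromide supplies dry HBr and removes the water of ketalisation as the disiloxane, so the conjugated pyrrolyl ketone is driven to the dioxolane.

Step 4
Reactants: 8 2-(2-bromoethyl)-2-(4,5-dichloro-1H-pyrrol-2-yl)-1,3-dioxolane
Product: 9 tert-butyl 5-[2-(2-bromoethyl)-1,3-dioxolan-2-yl]-2,3-dichloro-1H-pyrrole-1-carboxylate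
Conditions: Boc2O (1.3 equiv), DMAP (0.1 equiv), MeCN, 0 °C → rt
Reagents that add atoms: di-tert-butyl dicarbonate, CC(C)(C)OC(=O)OC(=O)OC(C)(C)C
Why: DMAP-catalysed Boc protection of the pyrrole nitrogen, run without stoichiometric base so that no pyrrolide builds up to displace the bromide in a 5-exo N-alkylation.

Step 5
Reactants: 9 tert-butyl 5-[2-(2-bromoethyl)-1,3-dioxolan-2-yl]-2,3-dichloro-1H-pyrrole-1-carboxylate; 10 methyl acetoacetate
Product: 11 methyl 2-acetyl-4-{2-[1-(tert-butoxycarbonyl)-4,5-dichloro-1H-pyrrol-2-yl]-1,3-dioxolan-2-yl}butanoate (racemic)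
Conditions: 10 (2.5 equiv), NaH (2.2 equiv), THF–DMF, 0 °C; then 9, NaI (0.2 equiv), 45 °C
Reagents that add atoms: methyl acetoacetate (10), COC(=O)CC(C)=O
Why: Acetoacetic ester alkylation, in which the soft sodium enolate, used in excess to suppress dialkylation, displaces the primary halide at carbon (iodide-assisted SN2); the new stereocentre is racemic and disappears on enolisation in the next step.

Step 6
Reactants: 11 methyl 2-acetyl-4-{2-[1-(tert-butoxycarbonyl)-4,5-dichloro-1H-pyrrol-2-yl]-1,3-dioxolan-2-yl}butanoate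
Product: 12 methyl 2-(2-{2-[1-(tert-butoxycarbonyl)-4,5-dichloro-1H-pyrrol-2-yl]-1,3-dioxolan-2-yl}ethyl)-3-(trimethylsilyloxy)but-2-enoate
Conditions: Me3SiCl (2 equiv), Et3N (2.5 equiv), PhMe, rt, 48–72 h; filter under Ar, concentrate
Reagents that add atoms: chlorotrimethylsilane, C[Si](C)(C)Cl
Why: Silyl enol ether formation by O-silylation of the β-keto ester enol with an amine base, conditions under which the carbamate, the ketal and the ester are inert.

Step 7
Reactants: 12 methyl 2-(2-{2-[1-(tert-butoxycarbonyl)-4,5-dichloro-1H-pyrrol-2-yl]-1,3-dioxolan-2-yl}ethyl)-3-(trimethylsilyloxy)but-2-enoate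
Product: 13 tert-butyl 2,3-dichloro-5-(2-{3-[methoxy(trimethylsilyloxy)methylidene]-4-(trimethylsilyloxy)pent-4-en-1-yl}-1,3-dioxolan-2-yl)-1H-pyrrole-1-carboxylate, the 2-substituted 1-methoxy-1,3-bis(trimethylsilyloxy)buta-1,3-diene
Conditions: LiN(iPr)2 (1.2 equiv), THF, −78 °C; Me3SiCl (1.4 equiv), −78 °C → rt; pentane, filter under Ar; used crude
Reagents that add atoms: chlorotrimethylsilane, C[Si](C)(C)Cl
Why: Vinylogous deprotonation of the β-silyloxy enoate at its methyl group and O-silylation of the resulting dienolate, the standard two-stage entry to 1,3-bis(silyloxy)dienes; the ketal leaves no other acidic C–H and the hindered amide at −78 °C spares the N-Boc group.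

Step 8
Reactants: 3 4,5-dichloro-N-methoxy-N-methyl-1H-pyrrole-2-carboxamide
Product: 14 tert-butyl 2,3-dichloro-5-[methoxy(methyl)carbamoyl]-1H-pyrrole-1-carboxylate
Conditions: Boc2O (1.3 equiv), DMAP (0.1 equiv), MeCN, rt
Reagents that add atoms: di-tert-butyl dicarbonate, CC(C)(C)OC(=O)OC(=O)OC(C)(C)C
Why: DMAP-catalysed Boc protection of an acidic acylpyrrole N–H, placed before the alkyne is introduced so that no nucleophilic catalyst ever meets the ynone.

Step 9
Reactants: 14 tert-butyl 2,3-dichloro-5-[methoxy(methyl)carbamoyl]-1H-pyrrole-1-carboxylate; 15 ethynylmagnesium bromide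
Product: 17 tert-butyl 2,3-dichloro-5-propioloyl-1H-pyrrole-1-carboxylate, via magnesium hemiaminal 16 (not isolated)
Conditions: HC≡CMgBr (1.5 equiv), THF, −40 → 0 °C; inverse quench into cold 1 M HCl
Reagents that add atoms: ethynylmagnesium bromide (15), C#C[Mg]Br
Why: Weinreb ketone synthesis, in which the slim acetylide should add to the amide faster than to the hindered tert-butyl carbamate at low temperature, the chelated adduct keeps the ynone masked until the quench, and the inverse acidic quench holds the released hydroxylamine as its salt.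

Step 10
Reactants: 13 the 2-substituted 1-methoxy-1,3-bis(trimethylsilyloxy)buta-1,3-diene; 17 tert-butyl 2,3-dichloro-5-propioloyl-1H-pyrrole-1-carboxylate
Product: 20 tert-butyl 5-[3-(2-{2-[1-(tert-butoxycarbonyl)-4,5-dichloro-1H-pyrrol-2-yl]-1,3-dioxolan-2-yl}ethyl)-2,4-dihydroxybenzoyl]-2,3-dichloro-1H-pyrrole-1-carboxylate, via cyclohexadiene adduct 18 (not isolated), via bis(trimethylsilyl) ether 19 (not isolated)
Conditions: 13 (1.4 equiv), PhMe, 0 °C → rt (45 °C if slow); then 10% aq. citric acid, THF, 0 °C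
Reagents that add atoms: none
Why: The electron-rich diene 13 and the electron-poor ynone 17 should combine in a strongly asynchronous, normal-electron-demand (4+2) cycloaddition: the CH2 terminus of the diene (future C5) bonds to the ynone β-carbon (future C6) and the ketene-acetal carbon (future C2) bonds to the α-carbon (future C1), giving the 1,4-cyclohexadiene 18. Loss of methanol from the former ketene-acetal carbon aromatises the ring to 19, and the mild acid work-up hydrolyses the two aryl silyl ethers to 20. The closest known reaction type is the Diels–Alder/aromatisation of 1-alkoxy-1,3-bis(silyloxy)butadienes with acetylenic ketones and esters, which gives 2,4-dihydroxyaryl carbonyl compounds. Ring B closes as a six-membered carbocycle by intermolecular (4+2) annulation; in the stepwise limit the second bond forms by 6-exo-trig attack of the allenolate α-carbon on the ester-level carbon. No stereocentre is set, because the only sp3 ring centre of 18 is lost on aromatisation. The step needs regio- and chemoselectivity: the largest HOMO coefficient (diene CH2 terminus, pushed by both oxygen donors) pairs with the largest LUMO coefficient (ynone β-carbon), the absence of a Lewis acid keeps the diene off the ketone carbonyl, and Boc and the dioxolane remove every acidic N–H and enolisable C–H that could protodesilylate the diene.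

Step 11
Reactants: 20 the Boc- and ketal-protected resorcinol
Product: 21 dihydrotetrachlorizine, 1-(4,5-dichloro-1H-pyrrol-2-yl)-3-[3-(4,5-dichloro-1H-pyrrole-2-carbonyl)-2,6-dihydroxyphenyl]propan-1-one
Conditions: TFA–H2O (9:1), CH2Cl2, 0 °C → rt
Reagents that add atoms: water, O
Why: Acidolysis of both tert-butyl carbamates and hydrolysis of the dioxolane should proceed together in aqueous trifluoroacetic acid, to which the aryl ketones, the phenols and the chloropyrroles are inert, while the water also intercepts tert-butyl cations before they reach the resorcinol ring.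

**Compound list**

1 | 4,5-dichloro-1H-pyrrole-2-carboxylic acid | O=C(O)c1cc(Cl)c(Cl)[nH]1 | starting material
2 | (4,5-dichloro-1H-pyrrol-2-yl)(1H-imidazol-1-yl)methanone (acyl imidazolide) | O=C(c1cc(Cl)c(Cl)[nH]1)n1ccnc1 | intermediate
3 | 4,5-dichloro-N-methoxy-N-methyl-1H-pyrrole-2-carboxamide | CON(C)C(=O)c1cc(Cl)c(Cl)[nH]1 | intermediate
4 | vinylmagnesium bromide | C=C[Mg]Br | starting material
5 | bis(bromomagnesium) salt of the tetrahedral vinyl adduct of 3 (O–MgBr and N–MgBr; racemic) | C=CC(O[Mg]Br)(N(C)OC)c1cc(Cl)c(Cl)n1[Mg]Br | intermediate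
6 | 1-(4,5-dichloro-1H-pyrrol-2-yl)prop-2-en-1-one | C=CC(=O)c1cc(Cl)c(Cl)[nH]1 | intermediate
7 | 3-bromo-1-(4,5-dichloro-1H-pyrrol-2-yl)propan-1-one | O=C(CCBr)c1cc(Cl)c(Cl)[nH]1 | intermediate
8 | 2-(2-bromoethyl)-2-(4,5-dichloro-1H-pyrrol-2-yl)-1,3-dioxolane | BrCCC1(c2cc(Cl)c(Cl)[nH]2)OCCO1 | intermediate
9 | tert-butyl 5-[2-(2-bromoethyl)-1,3-dioxolan-2-yl]-2,3-dichloro-1H-pyrrole-1-carboxylate | BrCCC1(c2cc(Cl)c(Cl)n2C(=O)OC(C)(C)C)OCCO1 | intermediate
10 | methyl acetoacetate | COC(=O)CC(C)=O | starting material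
11 | methyl 2-acetyl-4-{2-[1-(tert-butoxycarbonyl)-4,5-dichloro-1H-pyrrol-2-yl]-1,3-dioxolan-2-yl}butanoate (racemic) | COC(=O)C(CCC1(c2cc(Cl)c(Cl)n2C(=O)OC(C)(C)C)OCCO1)C(C)=O | intermediate
12 | methyl 2-(2-{2-[1-(tert-butoxycarbonyl)-4,5-dichloro-1H-pyrrol-2-yl]-1,3-dioxolan-2-yl}ethyl)-3-(trimethylsilyloxy)but-2-enoate (E/Z mixture) | COC(=O)C(CCC1(c2cc(Cl)c(Cl)n2C(=O)OC(C)(C)C)OCCO1)=C(C)O[Si](C)(C)C | intermediate
13 | tert-butyl 2,3-dichloro-5-(2-{3-[methoxy(trimethylsilyloxy)methylidene]-4-(trimethylsilyloxy)pent-4-en-1-yl}-1,3-dioxolan-2-yl)-1H-pyrrole-1-carboxylate (E/Z mixture at the ketene acetal) | COC(O[Si](C)(C)C)=C(CCC1(c2cc(Cl)c(Cl)n2C(=O)OC(C)(C)C)OCCO1)C(=C)O[Si](C)(C)C | intermediate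
14 | tert-butyl 2,3-dichloro-5-[methoxy(methyl)carbamoyl]-1H-pyrrole-1-carboxylate | CON(C)C(=O)c1cc(Cl)c(Cl)n1C(=O)OC(C)(C)C | intermediate
15 | ethynylmagnesium bromide | C#C[Mg]Br | starting material
16 | bromomagnesium salt of the tetrahedral ethynyl adduct of 14 (racemic) | C#CC(O[Mg]Br)(N(C)OC)c1cc(Cl)c(Cl)n1C(=O)OC(C)(C)C | intermediate
17 | tert-butyl 2,3-dichloro-5-propioloyl-1H-pyrrole-1-carboxylate | C#CC(=O)c1cc(Cl)c(Cl)n1C(=O)OC(C)(C)C | intermediate
18 | 1,4-cyclohexadiene cycloadduct: 6-methoxy-4,6-bis(trimethylsilyloxy)cyclohexa-1,4-diene carrying the N-Boc-pyrrolylcarbonyl group at C1 and the ketal chain at C5 (racemic) | COC1(O[Si](C)(C)C)C(C(=O)c2cc(Cl)c(Cl)n2C(=O)OC(C)(C)C)=CCC(O[Si](C)(C)C)=C1CCC1(c2cc(Cl)c(Cl)n2C(=O)OC(C)(C)C)OCCO1 | intermediate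
19 | bis(trimethylsilyl) ether of 20 | C[Si](C)(C)Oc1ccc(C(=O)c2cc(Cl)c(Cl)n2C(=O)OC(C)(C)C)c(O[Si](C)(C)C)c1CCC1(c2cc(Cl)c(Cl)n2C(=O)OC(C)(C)C)OCCO1 | intermediate
20 | tert-butyl 5-[3-(2-{2-[1-(tert-butoxycarbonyl)-4,5-dichloro-1H-pyrrol-2-yl]-1,3-dioxolan-2-yl}ethyl)-2,4-dihydroxybenzoyl]-2,3-dichloro-1H-pyrrole-1-carboxylate | O=C(c1ccc(O)c(CCC2(c3cc(Cl)c(Cl)n3C(=O)OC(C)(C)C)OCCO2)c1O)c1cc(Cl)c(Cl)n1C(=O)OC(C)(C)C | intermediate
21 | dihydrotetrachlorizine | O=C(CCc1c(O)ccc(C(=O)c2cc(Cl)c(Cl)[nH]2)c1O)c1cc(Cl)c(Cl)[nH]1 | target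

**Step count.** Total: 11 steps. Longest linear sequence: 9 steps (steps 1–7, 10, 11); steps 8 and 9 make the second partner from compound 3.

**Steps most likely to fail**

1. Step 10. The diene may be protodesilylated before it reacts, the addition may stop at an open-chain Michael adduct that does not close, or the partners may combine with reversed orientation. Fallback, setting out from vinyl ketone 6 and acid 1 and coming back at target 21: ring B is taken from a bought arene and the aroyl group enters by electrophilic substitution. The diarylcuprate made from 1,3-dimethoxybenzene (n-BuLi; then CuBr·SMe2; Me3SiCl) is added in conjugate fashion to 6, whose N–H is first removed with LiN(SiMe3)2, to give 1-(4,5-dichloro-1H-pyrrol-2-yl)-3-(2,6-dimethoxyphenyl)propan-1-one F1. Acid 1 with oxalyl chloride and catalytic DMF gives 4,5-dichloro-1H-pyrrole-2-carbonyl chloride F2. Friedel–Crafts acylation of F1 with F2 and AlCl3 should go para to one methoxy group and ortho to the other, giving (4,5-dichloro-1H-pyrrol-2-yl){3-[3-(4,5-dichloro-1H-pyrrol-2-yl)-3-oxopropyl]-2,4-dimethoxyphenyl}methanone F3. Demethylation with BBr3 then gives 21.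

2. Step 3. Ketalisation of a carbonyl that behaves as a vinylogous amide may stay incomplete, and the free N–H pyrrole may oligomerise in strong acid. Fallback, setting out from vinyl ketone 6 and coming back at bromoketal 9: the ketal is made on the N-acylated pyrrole without protic acid and the bromide is introduced afterwards. Boc2O with catalytic DMAP gives tert-butyl 5-acryloyl-2,3-dichloro-1H-pyrrole-1-carboxylate F4. Ketalisation with Me3SiOCH2CH2OSiMe3 and catalytic Me3SiOTf in CH2Cl2 at −78 °C gives tert-butyl 2,3-dichloro-5-(2-vinyl-1,3-dioxolan-2-yl)-1H-pyrrole-1-carboxylate F5. Anti-Markovnikov hydroboration–oxidation (9-BBN; NaBO3·4H2O) gives tert-butyl 2,3-dichloro-5-[2-(2-hydroxyethyl)-1,3-dioxolan-2-yl]-1H-pyrrole-1-carboxylate F6. An Appel bromination (CBr4, PPh3, 2,6-lutidine) then gives 9.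

3. Step 9. The Grignard reagent may attack the carbamate carbonyl with loss of the Boc group, and released hydroxylamine may add to the ynone during the quench. Fallback, setting out from amide 14 and coming back at ynone 17: the acetylide is added to an aldehyde at −78 °C, where the carbamate is inert, and the ketone is reached by oxidation. Reduction of 14 with iBu2AlH at −78 °C gives tert-butyl 2,3-dichloro-5-formyl-1H-pyrrole-1-carboxylate F7. Addition of 15 at −78 °C with a cold acetic acid quench gives racemic tert-butyl 2,3-dichloro-5-(1-hydroxyprop-2-yn-1-yl)-1H-pyrrole-1-carboxylate F8. Dess–Martin oxidation buffered with NaHCO3 then gives 17.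

**Further compounds**

F1 | step 10 | 1-(4,5-dichloro-1H-pyrrol-2-yl)-3-(2,6-dimethoxyphenyl)propan-1-one | COc1cccc(OC)c1CCC(=O)c1cc(Cl)c(Cl)[nH]1
F2 | step 10 | 4,5-dichloro-1H-pyrrole-2-carbonyl chloride | O=C(Cl)c1cc(Cl)c(Cl)[nH]1
F3 | step 10 | (4,5-dichloro-1H-pyrrol-2-yl){3-[3-(4,5-dichloro-1H-pyrrol-2-yl)-3-oxopropyl]-2,4-dimethoxyphenyl}methanone | COc1ccc(C(=O)c2cc(Cl)c(Cl)[nH]2)c(OC)c1CCC(=O)c1cc(Cl)c(Cl)[nH]1
F4 | step 3 | tert-butyl 5-acryloyl-2,3-dichloro-1H-pyrrole-1-carboxylate | C=CC(=O)c1cc(Cl)c(Cl)n1C(=O)OC(C)(C)C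
F5 | step 3 | tert-butyl 2,3-dichloro-5-(2-vinyl-1,3-dioxolan-2-yl)-1H-pyrrole-1-carboxylate | C=CC1(c2cc(Cl)c(Cl)n2C(=O)OC(C)(C)C)OCCO1
F6 | step 3 | tert-butyl 2,3-dichloro-5-[2-(2-hydroxyethyl)-1,3-dioxolan-2-yl]-1H-pyrrole-1-carboxylate | OCCC1(c2cc(Cl)c(Cl)n2C(=O)OC(C)(C)C)OCCO1
F7 | step 9 | tert-butyl 2,3-dichloro-5-formyl-1H-pyrrole-1-carboxylate | O=Cc1cc(Cl)c(Cl)n1C(=O)OC(C)(C)C
F8 | step 9 | tert-butyl 2,3-dichloro-5-(1-hydroxyprop-2-yn-1-yl)-1H-pyrrole-1-carboxylate (racemic) | C#CC(O)c1cc(Cl)c(Cl)n1C(=O)OC(C)(C)C
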